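**Plan**

- Cuts: the (Z)-3-methylbuta-1,3-dienyl group at C8 goes back to a 2,2-dimethyl-2H-pyran fused across O7/C8, and that to a 7-O-(1,1-dimethylpropargyl) ether (C8–C bond). The chromanone is cut at O1–C8a, then at C4–C4a (aryl ketone), then in the three-carbon chain (β-keto amide, carbinol C–H). The dihydrofuran is cut at C2–C3 (carbene C–H insertion).
- The O1–C8a cut rests on ring A: C8a is ortho to the C4 carbonyl and meta to the oxygens on C5 and C7, so a 2-fluoroaryl ketone takes up the C2 alkoxide at C8a while the C2–O bond is never broken.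
- Forward: benzophenone → dihydrofuran ring (Rh carbene insertion, acid epimerisation to trans) → C5 ester → β-keto amide → (S)-carbinol → aryl ketone → dihydropyranone ring (SNAr) → hydrogenolysis → pyran ring on ring A (Claisen) → photochemical opening to the Z diene → deacetylation.
- Stereochemistry: dihydrofuran C3 from the chiral dirhodium carboxylate, its C2 by trans equilibration under acid, flavanone C2 from a Ru/TsDPEN transfer hydrogenation and kept through the ring closure; the Z alkene is the former ring alkene of the pyran.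
- Protecting groups: benzyl ethers mask all six phenols and fall in one neutral hydrogenolysis before any alkene exists; acetates carry the last steps, because the flavanone C2–O1 bond (a 2,4-dioxygenated benzylic ether) should not see acid.

Key step: step 14

Remark: Rh2(R-PTAD)4 is taken as the catalyst enantiomer that gives the (3R) centre in step 6; if the sense proves to be the reverse, Rh2(S-PTAD)4 is used and nothing else changes.

Abbreviations used in names:
- DBF-Bn = (2R,3R)-6-(benzyloxy)-2-[4-(benzyloxy)phenyl]-3-[3,5-bis(benzyloxy)phenyl]-2,3-dihydro-1-benzofuran-5-yl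
- DBF-OH = (2R,3R)-3-(3,5-dihydroxyphenyl)-6-hydroxy-2-(4-hydroxyphenyl)-2,3-dihydro-1-benzofuran-5-yl
- DBF-Ac = the tetraacetate of DBF-OH
- Chroman-4-one numbering: O1, C2, C3, C4(=O), C4a, C5–C8, C8a

**Route**

Step 1
Reactants: 1 5-bromo-2,4-dihydroxybenzaldehyde
Product: 2 4-(benzyloxy)-5-bromo-2-hydroxybenzaldehyde
Conditions: BnBr (1.05 equiv), NaHCO3, KI (cat.), MeCN, 60 °C
Reagents that add atoms: benzyl bromide, BrCc1ccccc1
Why: Williamson etherification in which the weak base ionises only the 4-OH (acidified by the ortho bromine and the para formyl group), the 2-OH being held in a hydrogen bond to the aldehyde.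

Step 2
Reactants: 2 4-(benzyloxy)-5-bromo-2-hydroxybenzaldehyde; 3 4-(benzyloxy)benzyl chloride
Product: 4 4-(benzyloxy)-2-{[4-(benzyloxy)benzyl]oxy}-5-bromobenzaldehyde
Conditions: K2CO3, DMF, 60 °C
Reagents that add atoms: none
Why: Williamson etherification of the remaining chelated phenol under stronger carbonate/DMF conditions installs the electron-rich benzyl ether whose CH2 later becomes C2 of the dihydrofuran.

Step 3
Reactants: 5 1,3-bis(benzyloxy)-5-bromobenzene; 4 4-(benzyloxy)-2-{[4-(benzyloxy)benzyl]oxy}-5-bromobenzaldehyde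
Product: 7 racemic [4-(benzyloxy)-2-{[4-(benzyloxy)benzyl]oxy}-5-bromophenyl][3,5-bis(benzyloxy)phenyl]methanol, via arylmagnesium bromide 6 (not isolated)
Conditions: Mg, THF, 50 °C; then 4, THF, 0 °C; aq. NH4Cl
Reagents that add atoms: none
Why: Grignard addition to the aldehyde, the aryl bromide of 4 being inert to an arylmagnesium halide at 0 °C.

Step 4
Reactants: 7 racemic diarylmethanol
Product: 8 [4-(benzyloxy)-2-{[4-(benzyloxy)benzyl]oxy}-5-bromophenyl][3,5-bis(benzyloxy)phenyl]methanone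
Conditions: MnO2 (activated, excess), CH2Cl2, rt
Reagents that add atoms: none
Why: MnO2 oxidation of a doubly benzylic alcohol to the benzophenone, which also removes the racemic carbinol centre.

Step 5
Reactants: 8 benzophenone
Product: 9 hydrazone (C=N–NH2, E/Z mixture) of ketone 8
Conditions: N2H4·H2O (20 equiv), AcOH (cat.), EtOH, 85 °C, sealed tube
Reagents that add atoms: hydrazine, NN
Why: Hydrazone condensation, driven by a large excess of hydrazine that also suppresses azine formation on this hindered, electron-rich ketone.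

Step 6
Reactants: 9 hydrazone
Product: 11 (2S,3R)-6-(benzyloxy)-2-[4-(benzyloxy)phenyl]-3-[3,5-bis(benzyloxy)phenyl]-5-bromo-2,3-dihydro-1-benzofuran (2,3-cis), via diaryldiazomethane 10 (not isolated)
Conditions: MnO2, CH2Cl2, rt, filtration; then Rh2(R-PTAD)4 (1 mol %), CH2Cl2, 0 °C
Reagents that add atoms: none
Why: Dehydrogenation of the hydrazone to the diaryldiazomethane followed by dirhodium-catalysed donor/donor carbene 1,5 C–H insertion into the ether CH2 closes the dihydrofuran, the chiral carboxylate ligands choosing the carbene face (C3) and the concerted three-centre insertion placing the C2 aryl group cis to it.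

Step 7
Reactants: 11 cis-dihydrobenzofuran bromide
Product: 12 (2R,3R)-6-(benzyloxy)-2-[4-(benzyloxy)phenyl]-3-[3,5-bis(benzyloxy)phenyl]-5-bromo-2,3-dihydro-1-benzofuran (2,3-trans; DBF-Bn bromide)
Conditions: CF3CO2H (5 vol %), CH2Cl2, 0 °C → rt
Reagents that add atoms: none
Why: Acid-mediated epimerisation by reversible ionisation of the C2–O bond to the 4-(benzyloxy)benzyl cation and re-closure, which should settle on the more stable trans isomer while C3 is untouched.

Step 8
Reactants: 12 DBF-Bn bromide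
Product: 14 methyl DBF-Bn-carboxylate (ester carbon on C5 of the benzofuran), via aryllithium 13 (not isolated)
Conditions: n-BuLi (1.05 equiv), THF, −78 °C; cannulated into ClCO2Me (3 equiv), THF, −78 °C
Reagents that add atoms: methyl chloroformate, COC(=O)Cl
Why: Bromine–lithium exchange and acylation of the aryllithium by a chloroformate, with inverse addition into excess electrophile to prevent a second addition.

Step 9
Reactants: 14 methyl DBF-Bn-carboxylate; 15 N-methoxy-N-methylacetamide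
Product: 17 3-(DBF-Bn)-N-methoxy-N-methyl-3-oxopropanamide, via lithium enolate 16 (not isolated)
Conditions: 15 (3 equiv), LiN(iPr)2 (3 equiv), THF, −78 °C; then 14, −78 → 0 °C; aq. NH4Cl
Reagents that add atoms: none
Why: Crossed Claisen condensation of an amide enolate with the aryl ester, driven by deprotonation of the β-keto amide as it forms.

Step 10
Reactants: 17 β-keto Weinreb amide
Product: 18 (3S)-3-(DBF-Bn)-3-hydroxy-N-methoxy-N-methylpropanamide
Conditions: RuCl[(S,S)-TsDPEN](p-cymene) (2 mol %), HCO2H–Et3N (1:1), DMF, 30 °C; chromatographic removal of the minor epimer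
Reagents that add atoms: none
Why: Noyori–Ikariya asymmetric transfer hydrogenation in which the aryl group of the ketone takes the CH–π-stabilised position of the six-membered hydride-transfer transition state, so the (S,S) catalyst should give the (S) carbinol as it does with acetophenone, and the buffered formate medium avoids acid that would ionise this 2,4-dioxygenated benzylic alcohol.

Step 11
Reactants: 19 5-fluorobenzene-1,3-diol
Product: 20 1,3-bis(benzyloxy)-5-fluorobenzene
Conditions: BnBr (2.2 equiv), K2CO3, DMF, 50 °C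
Reagents that add atoms: benzyl bromide, BrCc1ccccc1
Why: Double Williamson etherification of a simple resorcinol.

Step 12
Reactants: 20 1,3-bis(benzyloxy)-5-fluorobenzene
Product: 21 1,5-bis(benzyloxy)-2-bromo-3-fluorobenzene
Conditions: NBS (1.0 equiv), MeCN, 0 °C → rt
Reagents that add atoms: N-bromosuccinimide, O=C1CCC(=O)N1Br
Why: Electrophilic aromatic bromination is expected para to one benzyloxy group and ortho to the other, at the less crowded site beside fluorine and not between the two benzyloxy groups, as in the 4-bromination of 1,3-dialkoxybenzenes.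

Step 13
Reactants: 21 1,5-bis(benzyloxy)-2-bromo-3-fluorobenzene; 18 (3S)-hydroxy Weinreb amide
Product: 23 (3S)-1-[2,4-bis(benzyloxy)-6-fluorophenyl]-3-(DBF-Bn)-3-hydroxypropan-1-one, via aryllithium 22 (not isolated)
Conditions: 21 (2.3 equiv), n-BuLi (2.2 equiv), THF, −78 °C; then 18, THF, −78 °C; aq. NH4Cl at −78 °C
Reagents that add atoms: none
Why: Bromine–lithium exchange fixes the metal between fluorine and benzyloxy and the Weinreb ketone synthesis stops at the chelated tetrahedral adduct, one equivalent of 22 being spent on the hydroxyl proton, while at −78 °C the 2-fluoroaryllithium should not lose LiF to an aryne.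

Step 14
Reactants: 23 (3S)-β-hydroxy 2-fluoroaryl ketone
Product: 25 (2S)-5,7-bis(benzyloxy)-2-(DBF-Bn)chroman-4-one, via sodium alkoxide 24 (not isolated)
Conditions: NaH (1.05 equiv), THF–DMF (4:1), −20 → 0 °C; pH 7 phosphate buffer
Reagents that add atoms: none
Why: NaH removes the carbinol proton irreversibly and the alkoxide 24 adds to C8a, the fluorine-bearing carbon ortho to the ketone, giving a Meisenheimer adduct whose charge is taken up by the C4 carbonyl before fluoride leaves. The closest known reaction type is the intramolecular SNAr etherification of o-fluoroaryl β-hydroxyalkyl ketones to chroman-4-ones. The one new ring, the dihydropyranone, closes in a 6-exo mode at the arene carbon (O1–C8a). No stereocentre is created: the carbinol C–O bond is never broken, so the (S) centre from step 10 becomes C2 with retention. The step needs substitution to outrun retro-aldol cleavage, dehydration and opening of the product to a chalcone; full conversion to the alkoxide leaves no enolate/hydroxide pair for E1cB loss of water, both benzyloxy groups are meta to C8a and do not oppose the developing charge, and fluoride is the leaving group that makes the addition step fastest. One equivalent of base, low temperature and a neutral quench keep 25 from enolising.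

Step 15
Reactants: 25 hexabenzyl flavanone
Product: 26 (2S)-2-(DBF-OH)-5,7-dihydroxychroman-4-one
Conditions: H2 (1 atm), Pd/C (10 wt %), THF–MeOH, rt
Reagents that add atoms: none
Why: Hydrogenolysis of the six O-benzyl ethers under neutral conditions, which should be much faster than cleavage of the two cyclic, secondary benzylic C–O bonds or reduction of the hydrogen-bonded aryl ketone.

Step 16
Reactants: 26 hexaphenol flavanone; 27 3-chloro-3-methylbut-1-yne
Product: 28 (2S)-2-(DBF-OH)-5-hydroxy-7-[(2-methylbut-3-yn-2-yl)oxy]chroman-4-one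
Conditions: 27 (1.1 equiv), CuCl2·2H2O (1 mol %), DBU (1.0 equiv), MeCN–DMF, −5 °C, under N2
Reagents that add atoms: none
Why: Copper-catalysed propargylic etherification (via a copper allenylidene) in which a single equivalent of base ionises the most acidic phenol, the 7-OH para to the C4 carbonyl, while the 5-OH is locked in its hydrogen bond and the low temperature protects C2.

Step 17
Reactants: 28 7-O-propargyl ether
Product: 29 (2S)-5-acetoxy-2-(DBF-Ac)-7-[(2-methylbut-3-yn-2-yl)oxy]chroman-4-one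
Conditions: Ac2O, pyridine, DMAP (cat.), CH2Cl2, 0 °C → rt
Reagents that add atoms: acetic anhydride, CC(=O)OC(C)=O
Why: Peracetylation (nucleophilic catalysis by DMAP also acylates the chelated 5-OH) removes the O5–H···O=C4 hydrogen bond before the rearrangement and gives a lipophilic substrate for the thermal and photochemical steps.

Step 18
Reactants: 29 pentaacetate propargyl ether
Product: 31 (2S)-5-acetoxy-2-(DBF-Ac)chroman-4-one carrying a 2,2-dimethyl-2H-pyran ring fused across O7 and C8 (C8–CH=CH–CMe2–O7), via allenyl phenol 30 (not isolated)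
Conditions: degassed PhCl, 130 °C, sealed tube
Reagents that add atoms: none
Why: Aromatic propargyl Claisen rearrangement, expected at C8 because with O5 acetylated and unable to chelate the carbonyl the C7–C8 bond should keep the higher double-bond character (as in 7-propargyloxy-coumarins and -chromanones), after which the allenyl phenol closes by 1,5-hydrogen shift and oxa-6π electrocyclisation.

Step 19
Reactants: 31 pyrano-fused flavanone pentaacetate
Product: 33 (2S)-5-acetoxy-2-(DBF-Ac)-7-hydroxy-8-[(1Z)-3-methylbuta-1,3-dien-1-yl]chroman-4-one, via quinone methide 32 (not isolated)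
Conditions: hν (350 nm, Pyrex), degassed MeCN, 0 °C, ca. 1 mM, to partial conversion; work-up cold, in the dark
Reagents that add atoms: none
Why: Photochemical 6π electrocyclic opening of the 2H-pyran to the cis-dienone followed by a thermal 1,7-hydrogen shift from a methyl group to the carbonyl oxygen, a known photoreaction of 2,2-dimethylchromenes, restores ring A as the 7-phenol and leaves the former ring alkene as the Z double bond, the acetylated O5 being unable to drain the excited state by proton transfer.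

Step 20
Reactants: 33 (Z)-dienyl phenol pentaacetate
Product: 34 (2S)-2-(DBF-OH)-5,7-dihydroxy-8-[(1Z)-3-methylbuta-1,3-dien-1-yl]chroman-4-one (CNP0284772.1)
Conditions: Me2N(CH2)3NH2 (8 equiv), THF, 0 °C; aq. NaH2PO4, cold
Reagents that add atoms: none
Why: Aminolysis of the five aryl acetates by a primary amine at 0 °C should free the phenols without opening the flavanone or warming the diene, which as its 7-phenoxide cannot revert to the pyran.

**Compound list**

1 | 5-bromo-2,4-dihydroxybenzaldehyde | O=Cc1cc(Br)c(O)cc1O | starting material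
2 | 4-(benzyloxy)-5-bromo-2-hydroxybenzaldehyde | O=Cc1cc(Br)c(OCc2ccccc2)cc1O | intermediate
3 | 4-(benzyloxy)benzyl chloride | ClCc1ccc(OCc2ccccc2)cc1 | starting material
4 | 4-(benzyloxy)-2-{[4-(benzyloxy)benzyl]oxy}-5-bromobenzaldehyde | O=Cc1cc(Br)c(OCc2ccccc2)cc1OCc1ccc(OCc2ccccc2)cc1 | intermediate
5 | 1,3-bis(benzyloxy)-5-bromobenzene | Brc1cc(OCc2ccccc2)cc(OCc2ccccc2)c1 | starting material
6 | [3,5-bis(benzyloxy)phenyl]magnesium bromide | Br[Mg]c1cc(OCc2ccccc2)cc(OCc2ccccc2)c1 | intermediate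
7 | racemic [4-(benzyloxy)-2-{[4-(benzyloxy)benzyl]oxy}-5-bromophenyl][3,5-bis(benzyloxy)phenyl]methanol | OC(c1cc(OCc2ccccc2)cc(OCc2ccccc2)c1)c1cc(Br)c(OCc2ccccc2)cc1OCc1ccc(OCc2ccccc2)cc1 | intermediate
8 | [4-(benzyloxy)-2-{[4-(benzyloxy)benzyl]oxy}-5-bromophenyl][3,5-bis(benzyloxy)phenyl]methanone | O=C(c1cc(OCc2ccccc2)cc(OCc2ccccc2)c1)c1cc(Br)c(OCc2ccccc2)cc1OCc1ccc(OCc2ccccc2)cc1 | intermediate
9 | hydrazone of ketone 8 | NN=C(c1cc(OCc2ccccc2)cc(OCc2ccccc2)c1)c1cc(Br)c(OCc2ccccc2)cc1OCc1ccc(OCc2ccccc2)cc1 | intermediate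
10 | [4-(benzyloxy)-2-{[4-(benzyloxy)benzyl]oxy}-5-bromophenyl][3,5-bis(benzyloxy)phenyl]diazomethane | [N-]=[N+]=C(c1cc(OCc2ccccc2)cc(OCc2ccccc2)c1)c1cc(Br)c(OCc2ccccc2)cc1OCc1ccc(OCc2ccccc2)cc1 | intermediate
11 | (2S,3R)-6-(benzyloxy)-2-[4-(benzyloxy)phenyl]-3-[3,5-bis(benzyloxy)phenyl]-5-bromo-2,3-dihydro-1-benzofuran (cis) | Brc1cc2c(cc1OCc1ccccc1)O[C@H](c1ccc(OCc3ccccc3)cc1)[C@@H]2c1cc(OCc2ccccc2)cc(OCc2ccccc2)c1 | intermediate
12 | (2R,3R)-6-(benzyloxy)-2-[4-(benzyloxy)phenyl]-3-[3,5-bis(benzyloxy)phenyl]-5-bromo-2,3-dihydro-1-benzofuran (trans; DBF-Bn bromide) | Brc1cc2c(cc1OCc1ccccc1)O[C@@H](c1ccc(OCc3ccccc3)cc1)[C@@H]2c1cc(OCc2ccccc2)cc(OCc2ccccc2)c1 | intermediate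
13 | DBF-Bn lithium (lithium on C5 of the benzofuran) | [Li]c1cc2c(cc1OCc1ccccc1)O[C@@H](c1ccc(OCc3ccccc3)cc1)[C@@H]2c1cc(OCc2ccccc2)cc(OCc2ccccc2)c1 | intermediate
14 | methyl DBF-Bn-carboxylate | COC(=O)c1cc2c(cc1OCc1ccccc1)O[C@@H](c1ccc(OCc3ccccc3)cc1)[C@@H]2c1cc(OCc2ccccc2)cc(OCc2ccccc2)c1 | intermediate
15 | N-methoxy-N-methylacetamide | CC(=O)N(C)OC | starting material
16 | lithium enolate of N-methoxy-N-methylacetamide | [Li]OC(=C)N(C)OC | intermediate
17 | 3-(DBF-Bn)-N-methoxy-N-methyl-3-oxopropanamide | CON(C)C(=O)CC(=O)c1cc2c(cc1OCc1ccccc1)O[C@@H](c1ccc(OCc3ccccc3)cc1)[C@@H]2c1cc(OCc2ccccc2)cc(OCc2ccccc2)c1 | intermediate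
18 | (3S)-3-(DBF-Bn)-3-hydroxy-N-methoxy-N-methylpropanamide | CON(C)C(=O)C[C@H](O)c1cc2c(cc1OCc1ccccc1)O[C@@H](c1ccc(OCc3ccccc3)cc1)[C@@H]2c1cc(OCc2ccccc2)cc(OCc2ccccc2)c1 | intermediate
19 | 5-fluorobenzene-1,3-diol | Oc1cc(O)cc(F)c1 | starting material
20 | 1,3-bis(benzyloxy)-5-fluorobenzene | Fc1cc(OCc2ccccc2)cc(OCc2ccccc2)c1 | intermediate
21 | 1,5-bis(benzyloxy)-2-bromo-3-fluorobenzene | Fc1cc(OCc2ccccc2)cc(OCc2ccccc2)c1Br | intermediate
22 | [2,4-bis(benzyloxy)-6-fluorophenyl]lithium | [Li]c1c(F)cc(OCc2ccccc2)cc1OCc1ccccc1 | intermediate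
23 | (3S)-1-[2,4-bis(benzyloxy)-6-fluorophenyl]-3-(DBF-Bn)-3-hydroxypropan-1-one | O=C(C[C@H](O)c1cc2c(cc1OCc1ccccc1)O[C@@H](c1ccc(OCc3ccccc3)cc1)[C@@H]2c1cc(OCc2ccccc2)cc(OCc2ccccc2)c1)c1c(F)cc(OCc2ccccc2)cc1OCc1ccccc1 | intermediate
24 | sodium alkoxide of 23 | O=C(C[C@H](O[Na])c1cc2c(cc1OCc1ccccc1)O[C@@H](c1ccc(OCc3ccccc3)cc1)[C@@H]2c1cc(OCc2ccccc2)cc(OCc2ccccc2)c1)c1c(F)cc(OCc2ccccc2)cc1OCc1ccccc1 | intermediate
25 | (2S)-5,7-bis(benzyloxy)-2-(DBF-Bn)chroman-4-one | O=C1C[C@@H](c2cc3c(cc2OCc2ccccc2)O[C@@H](c2ccc(OCc4ccccc4)cc2)[C@@H]3c2cc(OCc3ccccc3)cc(OCc3ccccc3)c2)Oc2cc(OCc3ccccc3)cc(OCc3ccccc3)c21 | intermediate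
26 | (2S)-2-(DBF-OH)-5,7-dihydroxychroman-4-one | O=C1C[C@@H](c2cc3c(cc2O)O[C@@H](c2ccc(O)cc2)[C@@H]3c2cc(O)cc(O)c2)Oc2cc(O)cc(O)c21 | intermediate
27 | 3-chloro-3-methylbut-1-yne | C#CC(C)(C)Cl | starting material
28 | (2S)-2-(DBF-OH)-5-hydroxy-7-[(2-methylbut-3-yn-2-yl)oxy]chroman-4-one | O=C1C[C@@H](c2cc3c(cc2O)O[C@@H](c2ccc(O)cc2)[C@@H]3c2cc(O)cc(O)c2)Oc2cc(OC(C)(C)C#C)cc(O)c21 | intermediate
29 | (2S)-5-acetoxy-2-(DBF-Ac)-7-[(2-methylbut-3-yn-2-yl)oxy]chroman-4-one | O=C1C[C@@H](c2cc3c(cc2OC(C)=O)O[C@@H](c2ccc(OC(C)=O)cc2)[C@@H]3c2cc(OC(C)=O)cc(OC(C)=O)c2)Oc2cc(OC(C)(C)C#C)cc(OC(C)=O)c21 | intermediate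
30 | (2S)-5-acetoxy-2-(DBF-Ac)-7-hydroxy-8-(3-methylbuta-1,2-dien-1-yl)chroman-4-one | O=C1C[C@@H](c2cc3c(cc2OC(C)=O)O[C@@H](c2ccc(OC(C)=O)cc2)[C@@H]3c2cc(OC(C)=O)cc(OC(C)=O)c2)Oc2c(C=C=C(C)C)c(O)cc(OC(C)=O)c21 | intermediate
31 | (2S)-5-acetoxy-2-(DBF-Ac)chroman-4-one with a 2,2-dimethyl-2H-pyran ring fused across O7 and C8 | O=C1C[C@@H](c2cc3c(cc2OC(C)=O)O[C@@H](c2ccc(OC(C)=O)cc2)[C@@H]3c2cc(OC(C)=O)cc(OC(C)=O)c2)Oc2c3C=CC(C)(C)Oc3cc(OC(C)=O)c21 | intermediate
32 | ring-opened o-quinone methide of 31 (C7=O, C8=CH–CH=CMe2) | O=C1C[C@@H](c2cc3c(cc2OC(C)=O)O[C@@H](c2ccc(OC(C)=O)cc2)[C@@H]3c2cc(OC(C)=O)cc(OC(C)=O)c2)OC2=C1C(OC(C)=O)=CC(=O)/C2=C\C=C(C)C | intermediate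
33 | (2S)-5-acetoxy-2-(DBF-Ac)-7-hydroxy-8-[(1Z)-3-methylbuta-1,3-dien-1-yl]chroman-4-one | C=C(C)/C=C\c1c(O)cc(OC(C)=O)c2c1O[C@H](c1cc3c(cc1OC(C)=O)O[C@@H](c1ccc(OC(C)=O)cc1)[C@@H]3c1cc(OC(C)=O)cc(OC(C)=O)c1)CC2=O | intermediate
34 | (2S)-2-(DBF-OH)-5,7-dihydroxy-8-[(1Z)-3-methylbuta-1,3-dien-1-yl]chroman-4-one | C=C(C)/C=C\c1c(O)cc(O)c2c1O[C@H](c1cc3c(cc1O)O[C@@H](c1ccc(O)cc1)[C@@H]3c1cc(O)cc(O)c1)CC2=O | target

**Step count**

Total: 20 steps. Longest linear sequence: 18 steps (steps 1–10 and 13–20); steps 11–12 prepare the ring A unit that joins in step 13.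

**Steps most likely to fail**

Step 14. Retro-aldol fragmentation of the alkoxide with re-addition (loss of configuration at the carbinol), or base-induced opening of the product to a chalcone, may compete with a fluoride displacement slowed by the electron-rich ring. Fallback, from 12 back to 25: bromine–lithium exchange on 12 and a DMF quench would give DBF-Bn carbaldehyde F1. Claisen–Schmidt condensation of this with commercial 1-[2,4-bis(benzyloxy)-6-hydroxyphenyl]ethanone (KOH, EtOH–THF) would give the (E)-2'-hydroxychalcone F2. NaOAc in refluxing EtOH would then close the O1–C2 bond by oxa-Michael addition to a mixture of 25 and its (2R) epimer F3. Because the dihydrobenzofuran is already a single enantiomer these are diastereomers, to be separated by chromatography, and the (2R) epimer F3 can be returned to the equilibrium through chalcone F2.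

Step 16. Site selectivity among five reactive phenols may be poor (alkylation at the less acidic but more nucleophilic phenols, or multiple alkylation), and the base may epimerise C2. Fallback, from 26 back to 29: Ac2O/pyridine/DMAP would give the hexaacetate F4. Imidazole and PhSH in NMP at 0 °C, which cleave the most electrophilic aryl acetate of flavonoid peracetates, would give the 7-hydroxy pentaacetate F5, in which O7–H is the only free phenol. Propargylation of this as in step 16 gives 29 directly.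

Step 19. The ring opening may be inefficient, the acetyl group on O5 may migrate in a photo-Fries process, or the product may isomerise (Z to E) or re-close on work-up. Fallback without light, from 26 back to 34:
- The hexaacetate F4 and the 7-hydroxy pentaacetate F5 are made as above.
- NIS in MeCN at 0 °C would iodinate ortho to the only free phenol, expected at C8 since O5 is not chelated, to give the 8-iodo-7-hydroxy pentaacetate F6.
- Re-acetylation gives the 8-iodo hexaacetate F7, which blocks benzofuran formation in the coupling.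
- Sonogashira coupling with 2-methylbut-1-en-3-yne (Pd(PPh3)2Cl2, CuI, Et3N) gives the 8-(3-methylbut-3-en-1-yn-1-yl) hexaacetate F8.
- Semi-reduction of the aryl alkyne with zinc activated by Cu(OAc)2 and AgNO3 in aqueous MeOH gives the (Z)-dienyl hexaacetate F9.
- Aminolysis as in step 20 gives 34.

Further compounds
F1 | step 14 | DBF-Bn carbaldehyde, (2R,3R)-6-(benzyloxy)-2-[4-(benzyloxy)phenyl]-3-[3,5-bis(benzyloxy)phenyl]-2,3-dihydro-1-benzofuran-5-carbaldehyde | O=Cc1cc2c(cc1OCc1ccccc1)O[C@@H](c1ccc(OCc3ccccc3)cc1)[C@@H]2c1cc(OCc2ccccc2)cc(OCc2ccccc2)c1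
F2 | step 14 | (E)-1-[2,4-bis(benzyloxy)-6-hydroxyphenyl]-3-(DBF-Bn)prop-2-en-1-one | O=C(/C=C/c1cc2c(cc1OCc1ccccc1)O[C@@H](c1ccc(OCc3ccccc3)cc1)[C@@H]2c1cc(OCc2ccccc2)cc(OCc2ccccc2)c1)c1c(O)cc(OCc2ccccc2)cc1OCc1ccccc1
F3 | step 14 | (2R)-5,7-bis(benzyloxy)-2-(DBF-Bn)chroman-4-one | O=C1C[C@H](c2cc3c(cc2OCc2ccccc2)O[C@@H](c2ccc(OCc4ccccc4)cc2)[C@@H]3c2cc(OCc3ccccc3)cc(OCc3ccccc3)c2)Oc2cc(OCc3ccccc3)cc(OCc3ccccc3)c21
F4 | step 16 | (2S)-5,7-diacetoxy-2-(DBF-Ac)chroman-4-one | O=C1C[C@@H](c2cc3c(cc2OC(C)=O)O[C@@H](c2ccc(OC(C)=O)cc2)[C@@H]3c2cc(OC(C)=O)cc(OC(C)=O)c2)Oc2cc(OC(C)=O)cc(OC(C)=O)c21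
F5 | step 16 | (2S)-5-acetoxy-2-(DBF-Ac)-7-hydroxychroman-4-one | O=C1C[C@@H](c2cc3c(cc2OC(C)=O)O[C@@H](c2ccc(OC(C)=O)cc2)[C@@H]3c2cc(OC(C)=O)cc(OC(C)=O)c2)Oc2cc(O)cc(OC(C)=O)c21
F6 | step 19 | (2S)-5-acetoxy-2-(DBF-Ac)-7-hydroxy-8-iodochroman-4-one | O=C1C[C@@H](c2cc3c(cc2OC(C)=O)O[C@@H](c2ccc(OC(C)=O)cc2)[C@@H]3c2cc(OC(C)=O)cc(OC(C)=O)c2)Oc2c(I)c(O)cc(OC(C)=O)c21
F7 | step 19 | (2S)-5,7-diacetoxy-2-(DBF-Ac)-8-iodochroman-4-one | O=C1C[C@@H](c2cc3c(cc2OC(C)=O)O[C@@H](c2ccc(OC(C)=O)cc2)[C@@H]3c2cc(OC(C)=O)cc(OC(C)=O)c2)Oc2c(I)c(OC(C)=O)cc(OC(C)=O)c21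
F8 | step 19 | (2S)-5,7-diacetoxy-2-(DBF-Ac)-8-(3-methylbut-3-en-1-yn-1-yl)chroman-4-one | O=C1C[C@@H](c2cc3c(cc2OC(C)=O)O[C@@H](c2ccc(OC(C)=O)cc2)[C@@H]3c2cc(OC(C)=O)cc(OC(C)=O)c2)Oc2c(C#CC(C)=C)c(OC(C)=O)cc(OC(C)=O)c21
F9 | step 19 | (2S)-5,7-diacetoxy-2-(DBF-Ac)-8-[(1Z)-3-methylbuta-1,3-dien-1-yl]chroman-4-one | C=C(C)/C=C\c1c(OC(C)=O)cc(OC(C)=O)c2c1O[C@H](c1cc3c(cc1OC(C)=O)O[C@@H](c1ccc(OC(C)=O)cc1)[C@@H]3c1cc(OC(C)=O)cc(OC(C)=O)c1)CC2=O
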